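The route rests on disconnecting the C3–O bond of the dihydrofuran ring (ring B) back to a C3–H bond, with the oxygen delivered from the C2 side chain. The key step exploits the fact that the benzylic C3–H of ring B lies δ to the hydroxyl oxygen on the side-chain CH2 (O–CH2–C(=CH2)–C2–C3–H). In one operation the alkoxy radical of allylic alcohol 14, a (2S)-2-(3-hydroxyprop-1-en-2-yl)-2,3-dihydrobenzofuran, abstracts that hydrogen and the oxygen closes onto C3. This gives the cis-fused methylenetetrahydrofuran 16 and fixes C3–O cis to the C2 substituent. The bridging CH2 is the future formyl carbon. The side-chain ester of 14 is a placeholder; both isovalerates are installed late.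

Key step: step 9

Remark: the side-chain isovalerate cannot survive the hydride reduction of the lactone in step 11, so it serves only as protection through steps 8 to 10 and both secondary alcohols are acylated together in step 13; C2 changes its descriptor from S to R when C3 is oxygenated, with no change in geometry.

Step 1
Reactants: 1 4'-hydroxyacetophenone; 2 prenyl bromide
Product: 4 1-[4-hydroxy-3-(3-methylbut-2-en-1-yl)phenyl]ethan-1-one, via sodium 4-acetylphenolate 3 (not isolated)
Conditions: NaH (1.05 equiv), toluene, 0 °C to rt; then 2, rt to 60 °C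
Reagents that add atoms: none
Why: Ortho C-alkylation of a phenoxide, in which the sodium salt reacts as a tight ion pair in toluene so that the allylic bromide is steered to the free ortho carbon (the para position is blocked) and the dienone tautomerises back to the phenol.

Step 2
Reactants: 4 1-[4-hydroxy-3-(3-methylbut-2-en-1-yl)phenyl]ethan-1-one
Product: 5 1-[3-(3-methylbut-2-en-1-yl)-4-{[tri(propan-2-yl)silyl]oxy}phenyl]ethan-1-one
Conditions: i-Pr3SiCl, imidazole, DMF, rt
Reagents that add atoms: chlorotri(propan-2-yl)silane, CC(C)[Si](Cl)(C(C)C)C(C)C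
Why: Imidazole-promoted O-silylation, giving a bulky aryl silyl ether that keeps the phenol away from the oxidant and should survive the basic buffer of the next step.

Step 3
Reactants: 5 1-[3-(3-methylbut-2-en-1-yl)-4-{[tri(propan-2-yl)silyl]oxy}phenyl]ethan-1-one
Product: 6 1-[3-{[(2R)-3,3-dimethyloxiran-2-yl]methyl}-4-{[tri(propan-2-yl)silyl]oxy}phenyl]ethan-1-one
Conditions: 1,2:4,5-di-O-isopropylidene-β-D-erythro-2,3-hexodiulo-2,6-pyranose (0.3 equiv), KHSO5 (as 2KHSO5·KHSO4·K2SO4), K2CO3, Bu4NHSO4, MeCN/CH2(OMe)2/aq. Na2B4O7 buffer (pH 10.5), 0 °C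
Reagents that add atoms: potassium peroxymonosulfate, [K+].[O-]S(=O)(=O)OO
Why: Shi asymmetric epoxidation, in which the dioxirane of the D-fructose-derived ketone transfers oxygen to the trisubstituted alkene through a spiro transition state that for this ketone enantiomer should give the (R)-epoxide, while the aryl ketone and the silyl ether are inert.

Step 4
Reactants: 6 1-[3-{[(2R)-3,3-dimethyloxiran-2-yl]methyl}-4-{[tri(propan-2-yl)silyl]oxy}phenyl]ethan-1-one
Product: 8 1-[(2S)-2-(2-hydroxypropan-2-yl)-2,3-dihydro-1-benzofuran-5-yl]ethan-1-one, via tetrabutylammonium epoxy phenolate 7 (not isolated)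
Conditions: Bu4NF, THF, 0 to 50 °C
Reagents that add atoms: none
Why: Fluoride desilylation followed by intramolecular epoxide opening, in which the phenolate attacks the secondary epoxide carbon in a 5-exo-tet SN2 reaction with inversion, so that the (R)-epoxide gives (S)-configured C2 and the 6-endo attack at the tertiary carbon is disfavoured under basic conditions.

Step 5
Reactants: 8 1-[(2S)-2-(2-hydroxypropan-2-yl)-2,3-dihydro-1-benzofuran-5-yl]ethan-1-one
Product: 10 1-[(2S)-2-(prop-1-en-2-yl)-2,3-dihydro-1-benzofuran-5-yl]ethan-1-one, via sulfamate ester 9 (not isolated)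
Conditions: methyl N-(triethylammoniosulfonyl)carbamate (Burgess reagent), toluene, rt to 50 °C
Reagents that add atoms: none
Why: Burgess dehydration by syn elimination of the sulfamate ester through a cyclic transition state, which should take a proton from one of the two methyl groups (six accessible hydrogens against the single C2–H, whose loss would give a strained tetrasubstituted enol ether) and leaves C2 untouched.

Step 6
Reactants: 10 1-[(2S)-2-(prop-1-en-2-yl)-2,3-dihydro-1-benzofuran-5-yl]ethan-1-one
Product: 11 (1R)-1-[(2S)-2-(prop-1-en-2-yl)-2,3-dihydro-1-benzofuran-5-yl]ethan-1-ol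
Conditions: RuCl[(R,R)-TsDPEN](p-cymene) (1 mol%), HCO2H/Et3N (5:2), DMF, 40 °C
Reagents that add atoms: none
Why: Noyori asymmetric transfer hydrogenation, in which the ruthenium hydride of the (R,R)-diamine complex delivers hydride to the aryl methyl ketone through an outer-sphere six-membered transition state with the aryl group held against the arene ligand, which should set the (R)-carbinol and leave the isolated alkene alone.

Step 7
Reactants: 11 (1R)-1-[(2S)-2-(prop-1-en-2-yl)-2,3-dihydro-1-benzofuran-5-yl]ethan-1-ol; 12 3-methylbutanoic anhydride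
Product: 13 (1R)-1-[(2S)-2-(prop-1-en-2-yl)-2,3-dihydro-1-benzofuran-5-yl]ethyl 3-methylbutanoate
Conditions: Et3N, 4-(dimethylamino)pyridine (cat.), CH2Cl2, 0 °C to rt
Reagents that add atoms: none
Why: Acylation of the secondary alcohol by nucleophilic catalysis through the acylpyridinium ion, with retention at the carbinol carbon because its C–O bond is not broken.

Step 8
Reactants: 13 (1R)-1-[(2S)-2-(prop-1-en-2-yl)-2,3-dihydro-1-benzofuran-5-yl]ethyl 3-methylbutanoate
Product: 14 (1R)-1-[(2S)-2-(3-hydroxyprop-1-en-2-yl)-2,3-dihydro-1-benzofuran-5-yl]ethyl 3-methylbutanoate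
Conditions: SeO2 (0.5 equiv), t-BuOOH (2 equiv), CH2Cl2, rt
Reagents that add atoms: selenium dioxide, O=[Se]=O (transfers the oxygen); tert-butyl hydroperoxide, CC(C)(C)OO (stoichiometric oxygen source)
Why: Selenium dioxide allylic hydroxylation (ene reaction at the 1,1-disubstituted alkene, then [2,3]-sigmatropic shift), which in isopropenyl groups should take a methyl hydrogen in preference to the ring methine C2–H, with the hydroperoxide keeping selenium catalytic and limiting over-oxidation to the enal.

Step 9
Reactants: 14 (1R)-1-[(2S)-2-(3-hydroxyprop-1-en-2-yl)-2,3-dihydro-1-benzofuran-5-yl]ethyl 3-methylbutanoate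
Product: 16 (1R)-1-[(3aR,8bR)-3-methylidene-2,3,3a,8b-tetrahydrofuro[3,2-b][1]benzofuran-7-yl]ethyl 3-methylbutanoate, via hypoiodite 15 (not isolated)
Conditions: PhI(OAc)2 (1.5 equiv), I2 (0.5 equiv), NaHCO3, cyclohexane/CH2Cl2, visible light (tungsten lamp), 20 °C
Reagents that add atoms: none
Why: AcOI, formed in the flask from PhI(OAc)2 and I2, converts the primary hydroxyl of 14 into hypoiodite 15; visible light cleaves its weak O–I bond and the alkoxy radical takes the benzylic C3–H through a six-membered transition state (1,5-hydrogen transfer along O–CH2–C(=CH2)–C2–C3–H), after which the C3 radical is oxidised to the cation level, stabilised by the benzene ring (ring A) and by O1 through C7a, and is captured by the same oxygen. The closest known reaction type is the Suárez hypoiodite cyclisation of alcohols onto δ C–H bonds, the oxygen counterpart of the Hofmann–Löffler–Freytag reaction. The one new ring (ring C: O, CH2, C(=CH2), C2, C3) closes in the 5-exo mode at C3, 5-exo-trig on the cation because its C3–C3a double-bond character lies outside the new ring (the same bond would form by 5-exo-tet displacement if a C3 iodide were to intervene). The new C3 stereocentre is controlled by C2 alone: the three-atom tether reaches C3 only on the face that carries the side chain and a 5,5-bicycle can only be cis-fused, so C3–O ends up cis to the C2 substituent (8bR). The step needs site selectivity for C3–H over the side-chain ArCH(CH3)O methine, over C2–H and over the alkene, and it needs ring closure to outrun loss of the C2 proton, which would give a benzofuran. The substrate secures the first through the intramolecular six-membered hydrogen transfer (the ester methine is reachable only intermolecularly and is deactivated by its acyloxy group, and C2–H would need a five-membered transition state) and the second through the five-membered closure from an oxygen already held over C3, while NaHCO3 keeps the medium neutral so that neither the new benzylic ether nor the benzylic ester ionises.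

Step 10
Reactants: 16 (1R)-1-[(3aR,8bR)-3-methylidene-2,3,3a,8b-tetrahydrofuro[3,2-b][1]benzofuran-7-yl]ethyl 3-methylbutanoate
Product: 17 (1R)-1-[(3aR,8bR)-3-methylidene-2-oxo-2,3,3a,8b-tetrahydrofuro[3,2-b][1]benzofuran-7-yl]ethyl 3-methylbutanoate
Conditions: CrO3, 3,5-dimethylpyrazole, CH2Cl2, −20 °C
Reagents that add atoms: chromium trioxide, O=[Cr](=O)=O
Why: Allylic C–H oxidation by the chromium trioxide–pyrazole complex at the ring CH2, which is both allylic and next to the ether oxygen, the position at which 3-methylenetetrahydrofurans are known to be oxidised to α-methylene γ-lactones, with no stereocentre involved.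

Step 11
Reactants: 17 (1R)-1-[(3aR,8bR)-3-methylidene-2-oxo-2,3,3a,8b-tetrahydrofuro[3,2-b][1]benzofuran-7-yl]ethyl 3-methylbutanoate
Product: 18 (2R,3R)-5-[(1R)-1-hydroxyethyl]-2-(3-hydroxyprop-1-en-2-yl)-2,3-dihydro-1-benzofuran-3-ol
Conditions: i-Bu2AlH (6 equiv), CH2Cl2, −78 to 0 °C; aq. KNaC4H4O6
Reagents that add atoms: none
Why: Hydride reduction of the lactone to the diol by 1,2-addition (the exocyclic alkene is kept), with the side-chain isovalerate cleaved reductively in the same operation as planned and no C–O bond at a stereocentre broken.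

Step 12
Reactants: 18 (2R,3R)-5-[(1R)-1-hydroxyethyl]-2-(3-hydroxyprop-1-en-2-yl)-2,3-dihydro-1-benzofuran-3-ol
Product: 19 (2R,3R)-2-(3-{[tert-butyl(dimethyl)silyl]oxy}prop-1-en-2-yl)-5-[(1R)-1-hydroxyethyl]-2,3-dihydro-1-benzofuran-3-ol
Conditions: t-BuMe2SiCl (1.05 equiv), imidazole, CH2Cl2, −20 to 0 °C
Reagents that add atoms: tert-butyl(chloro)dimethylsilane, CC(C)(C)[Si](C)(C)Cl
Why: Chemoselective silylation, since the unhindered primary allylic alcohol should react far faster with the bulky silyl chloride than the two secondary benzylic alcohols.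

Step 13
Reactants: 19 (2R,3R)-2-(3-{[tert-butyl(dimethyl)silyl]oxy}prop-1-en-2-yl)-5-[(1R)-1-hydroxyethyl]-2,3-dihydro-1-benzofuran-3-ol; 12 3-methylbutanoic anhydride
Product: 20 (1R)-1-[(2R,3R)-2-(3-{[tert-butyl(dimethyl)silyl]oxy}prop-1-en-2-yl)-3-[(3-methylbutanoyl)oxy]-2,3-dihydro-1-benzofuran-5-yl]ethyl 3-methylbutanoate
Conditions: 12 (3 equiv), Et3N, 4-(dimethylamino)pyridine, CH2Cl2, 0 °C to rt
Reagents that add atoms: none
Why: Acylpyridinium-mediated acylation of both secondary alcohols with excess anhydride under basic, non-ionising conditions, with retention at both carbinol carbons.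

Step 14
Reactants: 20 (1R)-1-[(2R,3R)-2-(3-{[tert-butyl(dimethyl)silyl]oxy}prop-1-en-2-yl)-3-[(3-methylbutanoyl)oxy]-2,3-dihydro-1-benzofuran-5-yl]ethyl 3-methylbutanoate
Product: 21 (1R)-1-[(2R,3R)-2-(3-hydroxyprop-1-en-2-yl)-3-[(3-methylbutanoyl)oxy]-2,3-dihydro-1-benzofuran-5-yl]ethyl 3-methylbutanoate
Conditions: Bu4NF/AcOH (1:1), THF, 0 °C to rt
Reagents that add atoms: none
Why: Fluoride-mediated cleavage of the primary silyl ether, buffered with acetic acid so that the two esters should neither migrate nor eliminate.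

Step 15
Reactants: 21 (1R)-1-[(2R,3R)-2-(3-hydroxyprop-1-en-2-yl)-3-[(3-methylbutanoyl)oxy]-2,3-dihydro-1-benzofuran-5-yl]ethyl 3-methylbutanoate
Product: 22 (1R)-1-[(2R,3R)-3-[(3-methylbutanoyl)oxy]-2-(3-oxoprop-1-en-2-yl)-2,3-dihydro-1-benzofuran-5-yl]ethyl 3-methylbutanoate
Conditions: MnO2 (activated, excess), CH2Cl2, rt
Reagents that add atoms: none
Why: MnO2 oxidation of a primary allylic alcohol to the enal on the solid surface under neutral conditions, which should leave both esters and all three stereocentres untouched.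

Compound list
1 | 1-(4-hydroxyphenyl)ethan-1-one (4'-hydroxyacetophenone) | CC(=O)c1ccc(O)cc1 | starting material
2 | 1-bromo-3-methylbut-2-ene (prenyl bromide) | CC(C)=CCBr | starting material
3 | sodium 4-acetylphenolate | CC(=O)c1ccc([O-])cc1.[Na+] | intermediate
4 | 1-[4-hydroxy-3-(3-methylbut-2-en-1-yl)phenyl]ethan-1-one | CC(=O)c1ccc(O)c(CC=C(C)C)c1 | intermediate
5 | 1-[3-(3-methylbut-2-en-1-yl)-4-{[tri(propan-2-yl)silyl]oxy}phenyl]ethan-1-one | CC(=O)c1ccc(O[Si](C(C)C)(C(C)C)C(C)C)c(CC=C(C)C)c1 | intermediate
6 | 1-[3-{[(2R)-3,3-dimethyloxiran-2-yl]methyl}-4-{[tri(propan-2-yl)silyl]oxy}phenyl]ethan-1-one | CC(=O)c1ccc(O[Si](C(C)C)(C(C)C)C(C)C)c(C[C@H]2OC2(C)C)c1 | intermediate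
7 | tetrabutylammonium 4-acetyl-2-{[(2R)-3,3-dimethyloxiran-2-yl]methyl}phenolate | CC(=O)c1ccc([O-])c(C[C@H]2OC2(C)C)c1.CCCC[N+](CCCC)(CCCC)CCCC | intermediate
8 | 1-[(2S)-2-(2-hydroxypropan-2-yl)-2,3-dihydro-1-benzofuran-5-yl]ethan-1-one | CC(C)(O)[C@H]1Oc2ccc(C(C)=O)cc2C1 | intermediate
9 | triethylammonium salt of the N-(methoxycarbonyl)sulfamate ester of 8 | COC(=O)[N-]S(=O)(=O)OC(C)(C)[C@H]1Oc2ccc(C(C)=O)cc2C1.CC[NH+](CC)CC | intermediate
10 | 1-[(2S)-2-(prop-1-en-2-yl)-2,3-dihydro-1-benzofuran-5-yl]ethan-1-one | C=C(C)[C@H]1Oc2ccc(C(C)=O)cc2C1 | intermediate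
11 | (1R)-1-[(2S)-2-(prop-1-en-2-yl)-2,3-dihydro-1-benzofuran-5-yl]ethan-1-ol | C=C(C)[C@H]1Oc2ccc([C@@H](C)O)cc2C1 | intermediate
12 | 3-methylbutanoic anhydride (isovaleric anhydride) | CC(C)CC(=O)OC(=O)CC(C)C | starting material
13 | (1R)-1-[(2S)-2-(prop-1-en-2-yl)-2,3-dihydro-1-benzofuran-5-yl]ethyl 3-methylbutanoate | C=C(C)[C@H]1Oc2ccc([C@@H](C)OC(=O)CC(C)C)cc2C1 | intermediate
14 | (1R)-1-[(2S)-2-(3-hydroxyprop-1-en-2-yl)-2,3-dihydro-1-benzofuran-5-yl]ethyl 3-methylbutanoate | C=C(CO)[C@H]1Oc2ccc([C@@H](C)OC(=O)CC(C)C)cc2C1 | intermediate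
15 | (1R)-1-[(2S)-2-[3-(iodooxy)prop-1-en-2-yl]-2,3-dihydro-1-benzofuran-5-yl]ethyl 3-methylbutanoate | C=C(COI)[C@H]1Oc2ccc([C@@H](C)OC(=O)CC(C)C)cc2C1 | intermediate
16 | (1R)-1-[(3aR,8bR)-3-methylidene-2,3,3a,8b-tetrahydrofuro[3,2-b][1]benzofuran-7-yl]ethyl 3-methylbutanoate | C=C1CO[C@@H]2c3cc([C@@H](C)OC(=O)CC(C)C)ccc3O[C@H]12 | intermediate
17 | (1R)-1-[(3aR,8bR)-3-methylidene-2-oxo-2,3,3a,8b-tetrahydrofuro[3,2-b][1]benzofuran-7-yl]ethyl 3-methylbutanoate | C=C1C(=O)O[C@@H]2c3cc([C@@H](C)OC(=O)CC(C)C)ccc3O[C@H]12 | intermediate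
18 | (2R,3R)-5-[(1R)-1-hydroxyethyl]-2-(3-hydroxyprop-1-en-2-yl)-2,3-dihydro-1-benzofuran-3-ol | C=C(CO)[C@H]1Oc2ccc([C@@H](C)O)cc2[C@H]1O | intermediate
19 | (2R,3R)-2-(3-{[tert-butyl(dimethyl)silyl]oxy}prop-1-en-2-yl)-5-[(1R)-1-hydroxyethyl]-2,3-dihydro-1-benzofuran-3-ol | C=C(CO[Si](C)(C)C(C)(C)C)[C@H]1Oc2ccc([C@@H](C)O)cc2[C@H]1O | intermediate
20 | (1R)-1-[(2R,3R)-2-(3-{[tert-butyl(dimethyl)silyl]oxy}prop-1-en-2-yl)-3-[(3-methylbutanoyl)oxy]-2,3-dihydro-1-benzofuran-5-yl]ethyl 3-methylbutanoate | C=C(CO[Si](C)(C)C(C)(C)C)[C@H]1Oc2ccc([C@@H](C)OC(=O)CC(C)C)cc2[C@H]1OC(=O)CC(C)C | intermediate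
21 | (1R)-1-[(2R,3R)-2-(3-hydroxyprop-1-en-2-yl)-3-[(3-methylbutanoyl)oxy]-2,3-dihydro-1-benzofuran-5-yl]ethyl 3-methylbutanoate | C=C(CO)[C@H]1Oc2ccc([C@@H](C)OC(=O)CC(C)C)cc2[C@H]1OC(=O)CC(C)C | intermediate
22 | (1R)-1-[(2R,3R)-3-[(3-methylbutanoyl)oxy]-2-(3-oxoprop-1-en-2-yl)-2,3-dihydro-1-benzofuran-5-yl]ethyl 3-methylbutanoate | C=C(C=O)[C@H]1Oc2ccc([C@@H](C)OC(=O)CC(C)C)cc2[C@H]1OC(=O)CC(C)C | target

Total step count: 15. Longest linear sequence: 15 steps (1 to 22).

Steps most likely to fail

Step 9. The alkoxy radical may be diverted before the hydrogen transfer. Electrophilic iodine can add to the electron-rich 1,1-disubstituted alkene (including three-membered capture by the neighbouring oxygen) or iodinate ring A ortho to O1. The hypoiodite can also collapse to the enal by loss of HI, and after the transfer the C3 cation can lose the C2 proton and aromatise. The fallback sets out from 14 and makes the same C3–O bond by a two-electron path without iodine. DDQ (4 Å molecular sieves, 1,2-dichloroethane, rt to 50 °C) should abstract hydride from the O1-activated benzylic C3–H, and the tethered hydroxyl captures the cation from the face of the side chain. This is an oxidative benzylic C–H etherification of the kind known for alkoxyarenes with tethered alcohols. It comes back to the route at 16 and creates no new compound (F0).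

Step 10. Site selectivity of the chromium oxidant may be poor, with hydrogen abstraction at the benzylic ether C8b–H or the allylic C3a–H instead of the ring CH2, or with oxidative degradation of the alkene. The fallback sets out from 16 and reaches the lactone in two milder operations. SeO2 (cat.)/t-BuOOH in CH2Cl2 hydroxylates by the ene and [2,3]-shift pathway, which prefers CH2 over CH and does not touch benzylic ether C–H bonds. This should give the lactol (1R)-1-[(3aR,8bR)-2-hydroxy-3-methylidene-2,3,3a,8b-tetrahydrofuro[3,2-b][1]benzofuran-7-yl]ethyl 3-methylbutanoate F1 as a mixture of anomers. MnO2 in CH2Cl2 then oxidises this allylic lactol to the lactone, and the route is rejoined at 17.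

Step 1. O-alkylation and double alkylation of the ambident phenoxide may outrun the ortho C-alkylation. The fallback sets out from 1 and moves the carbon–carbon bond formation into a sigmatropic step. O-alkylation with 3-chloro-3-methylbut-1-yne (K2CO3, KI, CuI cat., acetone, reflux) gives 1-{4-[(2-methylbut-3-yn-2-yl)oxy]phenyl}ethan-1-one F2. Semi-hydrogenation (H2, Pd on CaCO3 poisoned with Pb(OAc)2, quinoline, EtOAc) gives 1-{4-[(2-methylbut-3-en-2-yl)oxy]phenyl}ethan-1-one F3. Aromatic Claisen rearrangement (N,N-diethylaniline, 130 °C) then delivers the allyl unit to the ortho carbon as the prenyl group and returns to the route at 4.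

Further compounds
F0 | step 9 | none | none
F1 | step 10 | (1R)-1-[(3aR,8bR)-2-hydroxy-3-methylidene-2,3,3a,8b-tetrahydrofuro[3,2-b][1]benzofuran-7-yl]ethyl 3-methylbutanoate (both anomers) | C=C1C(O)O[C@@H]2c3cc([C@@H](C)OC(=O)CC(C)C)ccc3O[C@H]12
F2 | step 1 | 1-{4-[(2-methylbut-3-yn-2-yl)oxy]phenyl}ethan-1-one | CC(=O)c1ccc(OC(C)(C)C#C)cc1
F3 | step 1 | 1-{4-[(2-methylbut-3-en-2-yl)oxy]phenyl}ethan-1-one | CC(=O)c1ccc(OC(C)(C)C=C)cc1
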